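**Plan**

- Retrosynthesis: (a) the sp–sp2 bond between the alkyne and the E-alkene is cut (Sonogashira) to give an ethynyl-oxolane ester and a C10 bromo-iodo-triene. (b) In the oxolane (O1, C2 with the ester arm, C3, C4, C5 with the alkyne) the O1–C2 bond and the arm bond between the first and second CH2 are cut together, leading to (3S)-1-(trimethylsilyl)hept-6-en-1-yn-3-ol and methyl acrylate. (c) The Z-alkene of the bromodiene is cut (Wittig) to a phosphonium salt and (2E)-3-bromoprop-2-enal.
- Enabling feature: O1 sits on the propargylic carbon C5, which is linked to C2 through C3 and C4, so O1 and C2 are the two ends of a 4-pentenol. C2 carries an exocyclic CH2 whose continuation CH2CH2CO2Me is one methyl acrylate unit. An oxidative O1–C2 closure that leaves a radical on that CH2 can therefore build the ring and the arm in one operation.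
- Forward order: acyl coupling to the ynone, transfer hydrogenation (sets C5), cobalt/O2 cyclisation–radical addition cascade (closes the only ring, sets C2), desilylation, then Sonogashira union with the side chain, which is made separately in four steps.
- Stereochemistry: C5 (S) comes from catalyst control in the Noyori reduction. C2 (R) comes from substrate control in the ring closure (2,5-trans). Alkene geometries come from syn-hydrozirconation (E-iodide), a lithium-free Wittig reaction (Z) and the E-bromoenal.

Key step: step 3

**Route**

Step 1
Reactants: 1 pent-4-enoyl chloride; 2 ethynyltrimethylsilane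
Product: 3 1-(trimethylsilyl)hept-6-en-1-yn-3-one
Conditions: PdCl2(PPh3)2 (2 mol %), CuI (4 mol %), Et3N (1.1 equiv), THF, rt
Reagents that add atoms: none
Why: Acyl Sonogashira coupling, in which the acid chloride adds oxidatively to zerovalent palladium (formed in the flask from PdCl2(PPh3)2), the copper acetylide transmetalates and reductive elimination should give the ynone, with only one equivalent of amine so that ketene formation from the enolisable acid chloride stays low.

Step 2
Reactants: 3 1-(trimethylsilyl)hept-6-en-1-yn-3-one
Product: 4 (3S)-1-(trimethylsilyl)hept-6-en-1-yn-3-ol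
Conditions: Ru(p-cymene)[(S,S)-TsDPEN] (amido complex, 1 mol %), i-PrOH, rt
Reagents that add atoms: none
Why: Noyori asymmetric transfer hydrogenation of an alkynyl ketone, in which the Ru–H/N–H pair of the (S,S)-catalyst should deliver hydrogen through the six-membered transition state to the face that gives the (S)-propargylic alcohol (the alkynyl group takes the place of the aryl group of aryl ketones), while the isolated alkene and the C–Si bond are untouched.

Step 3
Reactants: 4 (3S)-1-(trimethylsilyl)hept-6-en-1-yn-3-ol; 5 methyl acrylate
Product: 6 methyl 4-[(2R,5S)-5-[(trimethylsilyl)ethynyl]oxolan-2-yl]butanoate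
Conditions: Co(btfa)2 [cobalt bis(4,4,4-trifluoro-1-phenylbutane-1,3-dionate), divalent cobalt] (10 mol %), O2 (1 atm), 1,4-cyclohexadiene (excess, added slowly), 5 (10 equiv), toluene, 60 °C
Reagents that add atoms: none
Why: The divalent cobalt diketonate takes up the alkenol and O2 to give a trivalent cobalt peroxy species in which the hydroxyl oxygen adds to the internal alkene carbon as the alkene is oxidised, so the O1–C2 bond closes the oxolane in the 5-exo-trig mode and releases the (oxolan-2-yl)methyl radical. This nucleophilic primary radical adds to the β-carbon of methyl acrylate (Giese addition), and the α-ester radical takes a hydrogen atom from 1,4-cyclohexadiene, which also reduces the cobalt-bound peroxide to water and ends as benzene. The closest known reaction type is the aerobic cobalt-catalysed oxidative cyclisation of 4-pentenols (Mukaiyama type) run with alkylative instead of hydroxylative termination. The new stereocentre C2 is controlled by the existing carbinol centre: in the chair-like transition state of the cobalt-bound alkenol the alkynyl group lies pseudo-equatorial, which should place the two ring substituents 2,5-trans, that is (2R,5S). The step needs 5-exo over 6-endo closure, capture of the radical by the acrylate ahead of hydrogen transfer or O2 capture, and an inert triple bond; the terminal monosubstituted alkene secures the regiochemistry, the large excess of acrylate with slowly added cyclohexadiene secures the order of trapping, and the silyl cap together with the trans arrangement (radical carbon and alkyne on opposite ring faces) keeps the alkyne out of reach.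

Step 4
Reactants: 6 methyl 4-[(2R,5S)-5-[(trimethylsilyl)ethynyl]oxolan-2-yl]butanoate
Product: 7 methyl 4-[(2R,5S)-5-ethynyloxolan-2-yl]butanoate
Conditions: K2CO3 (0.2 equiv), MeOH, 0 °C to rt
Reagents that add atoms: none
Why: Base-catalysed methanolysis of the alkynyl C–Si bond (protodesilylation) should free the terminal alkyne, the ester being already a methyl ester so that exchange with the solvent changes nothing, and carbonate being too weak to epimerise either ether carbon.

Step 5
Reactants: 8 7-bromohept-1-yne
Product: 10 (1E)-7-bromo-1-iodohept-1-ene, via alkenylzirconocene chloride 9 (not isolated)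
Conditions: Cp2Zr(H)Cl (1.2 equiv), THF, rt; then I2, 0 °C
Reagents that add atoms: iodine, II
Why: Hydrozirconation–iodination, in which syn, anti-Markovnikov addition of Zr–H across the terminal alkyne and iodinolysis of the C–Zr bond with retention should give the E-iodoalkene, the primary alkyl bromide being tolerated at room temperature.

Step 6
Reactants: 10 (1E)-7-bromo-1-iodohept-1-ene
Product: 11 [(6E)-7-iodohept-6-en-1-yl]triphenylphosphonium bromide
Conditions: PPh3 (1.1 equiv), MeCN, reflux
Reagents that add atoms: triphenylphosphine, c1ccc(cc1)P(c1ccccc1)c1ccccc1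
Why: Quaternisation of the phosphine by SN2 substitution at the primary C–Br bond, the sp2 C–I bond being inert to the phosphine when no transition-metal catalyst is present.

Step 7
Reactants: 12 3,3-diethoxyprop-1-yne
Product: 14 (2E)-3-bromoprop-2-enal, via prop-2-ynal 13 (not isolated)
Conditions: 48% aq HBr, Et4NBr (cat.), CH2Cl2, 0 °C to rt
Reagents that add atoms: hydrogen bromide, Br; water, O
Why: Acid hydrolysis of the acetal to the ynal followed by conjugate hydrobromination, the haloenal equilibrating under HBr to the more stable E isomer, which is used at once as a cold solution because it is volatile and labile.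

Step 8
Reactants: 11 [(6E)-7-iodohept-6-en-1-yl]triphenylphosphonium bromide; 14 (2E)-3-bromoprop-2-enal
Product: 16 (1E,7Z,9E)-10-bromo-1-iododeca-1,7,9-triene, via phosphorus ylide 15 (not isolated)
Conditions: NaN(SiMe3)2 (1.0 equiv), THF, −78 °C; then 14, −78 °C to 0 °C
Reagents that add atoms: none
Why: Lithium-free Wittig olefination of a non-stabilised ylide, in which early, kinetically controlled formation of the cis-oxaphosphetane at −78 °C should give the new alkene Z, carbonyl addition outpacing addition–elimination at the bromine-bearing carbon, while the E C=C–Br unit is carried in unchanged and the E-iodoalkene is not attacked by one equivalent of the hindered amide.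

Step 9
Reactants: 7 methyl 4-[(2R,5S)-5-ethynyloxolan-2-yl]butanoate; 16 (1E,7Z,9E)-10-bromo-1-iododeca-1,7,9-triene
Product: 17 methyl 4-[(2R,5S)-5-[(3E,9Z,11E)-12-bromododeca-3,9,11-trien-1-yn-1-yl]oxolan-2-yl]butanoate
Conditions: Pd(PPh3)4 (5 mol %), CuI (10 mol %), Et3N, THF (degassed), 0 °C to rt, 16 (1.2 equiv), exclusion of light
Reagents that add atoms: none
Why: Sonogashira coupling with retention of alkene geometry, in which zerovalent palladium should insert into the alkenyl C–I bond far faster than into the dienyl C–Br bond at or below room temperature, so that with the alkyne as the limiting partner coupling takes place only at the iodide, the ester and both stereocentres being spectators.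

**Compound list**

1 | pent-4-enoyl chloride | C=CCCC(=O)Cl | starting material
2 | ethynyltrimethylsilane | C#C[Si](C)(C)C | starting material
3 | 1-(trimethylsilyl)hept-6-en-1-yn-3-one | C=CCCC(=O)C#C[Si](C)(C)C | intermediate
4 | (3S)-1-(trimethylsilyl)hept-6-en-1-yn-3-ol | C=CCC[C@@H](C#C[Si](C)(C)C)O | intermediate
5 | methyl acrylate | C=CC(=O)OC | starting material
6 | methyl 4-[(2R,5S)-5-[(trimethylsilyl)ethynyl]oxolan-2-yl]butanoate | COC(=O)CCC[C@@H]1CC[C@@H](C#C[Si](C)(C)C)O1 | intermediate
7 | methyl 4-[(2R,5S)-5-ethynyloxolan-2-yl]butanoate | COC(=O)CCC[C@@H]1CC[C@@H](C#C)O1 | intermediate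
8 | 7-bromohept-1-yne | BrCCCCCC#C | starting material
9 | [(1E)-7-bromohept-1-en-1-yl]chloridobis(cyclopentadienyl)zirconium (cyclopentadienyl rings drawn sigma-bonded) | BrCCCCC/C=C/[Zr](Cl)(C1C=CC=C1)C1C=CC=C1 | intermediate (not isolated)
10 | (1E)-7-bromo-1-iodohept-1-ene | BrCCCCC/C=C/I | intermediate
11 | [(6E)-7-iodohept-6-en-1-yl]triphenylphosphonium bromide | [Br-].I/C=C/CCCCC[P+](c1ccccc1)(c1ccccc1)c1ccccc1 | intermediate
12 | 3,3-diethoxyprop-1-yne | C#CC(OCC)OCC | starting material
13 | prop-2-ynal | C#CC=O | intermediate (not isolated)
14 | (2E)-3-bromoprop-2-enal | Br/C=C/C=O | intermediate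
15 | [(6E)-7-iodohept-6-en-1-ylidene]triphenylphosphorane | I/C=C/CCCCC=P(c1ccccc1)(c1ccccc1)c1ccccc1 | intermediate (not isolated)
16 | (1E,7Z,9E)-10-bromo-1-iododeca-1,7,9-triene | I/C=C/CCCC/C=C\C=C\Br | intermediate
17 | methyl 4-[(2R,5S)-5-[(3E,9Z,11E)-12-bromododeca-3,9,11-trien-1-yn-1-yl]oxolan-2-yl]butanoate | COC(=O)CCC[C@@H]1CC[C@@H](C#C/C=C/CCCC/C=C\C=C\Br)O1 | target

**Step count**

Total steps: 9. Longest linear sequence: 5 steps (steps 1, 2, 3, 4 and 9, from pent-4-enoyl chloride).

**Steps most likely to fail**

Step 3. The (oxolan-2-yl)methyl radical may be intercepted by hydrogen transfer from cyclohexadiene or by O2 before it adds to the acrylate. The acrylate may also telomerise, or autoxidation may start at the propargylic C–H bond. The fallback gives up the cascade and attaches the arm in a separate operation. It sets out from 4: Co(modp)2 [cobalt bis(1-morpholinocarbamoyl-4,4-dimethylpentane-1,3-dionate)], O2, t-BuOOH (cat.), i-PrOH, 55 °C should give, through the same 5-exo closure but with hydroxylative termination, [(2S,5S)-5-[(trimethylsilyl)ethynyl]oxolan-2-yl]methanol F1. The descriptor at C2 changes only because CH2OH outranks the ring carbon. I2, PPh3 and imidazole in CH2Cl2 would convert F1 into (2S,5S)-2-(iodomethyl)-5-[(trimethylsilyl)ethynyl]oxolane F2. A tin-free Giese addition of F2 to 5 [(Me3Si)3SiH, AIBN, excess 5, toluene, 80 °C] would then deliver 6, where the route is rejoined.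

Step 9. Oxidative addition may also take place at the dienyl C–Br bond, leading to double coupling or oligomers. Copper-mediated homocoupling of the alkyne and erosion of the bromodiene geometry on palladium are further risks. The fallback changes the order of events so that no second sp2 halide is present during the palladium step. It sets out from 7 and 10: Pd(PPh3)4, CuI, Et3N, THF, rt should give methyl 4-[(2R,5S)-5-[(3E)-9-bromonon-3-en-1-yn-1-yl]oxolan-2-yl]butanoate F3. PPh3 in MeCN at 70 °C would give [(6E)-9-[(2S,5R)-5-(4-methoxy-4-oxobutyl)oxolan-2-yl]non-6-en-8-yn-1-yl]triphenylphosphonium bromide F4. One equivalent of NaN(SiMe3)2 in THF at −78 °C, which the methyl ester should tolerate, would form the corresponding phosphorus ylide F5. Addition of 14 at −78 °C (Z-selective Wittig reaction as in step 8) would then give the target 17 directly.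

Step 8. Z selectivity may be lost, the ylide may add to the bromine-bearing carbon with loss of bromide, or the labile aldehyde may polymerise. The fallback brings in the bromine after the olefination. It sets out from 11: ylide 15 (NaN(SiMe3)2, THF, −78 °C) would be treated with the more robust (2E)-3-(tributylstannyl)prop-2-enal F6, made by MnO2 oxidation of commercial (2E)-3-(tributylstannyl)prop-2-en-1-ol in CH2Cl2. This should give tributyl[(1E,3Z,9E)-10-iododeca-1,3,9-trien-1-yl]stannane F7. Bromodestannylation with NBS in MeCN at 0 °C, which proceeds with retention at the stannylated carbon, would then give 16, where the route is rejoined. Step 7 is not needed on this path.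

Further compounds
F1 | step 3 | [(2S,5S)-5-[(trimethylsilyl)ethynyl]oxolan-2-yl]methanol | OC[C@@H]1CC[C@@H](C#C[Si](C)(C)C)O1
F2 | step 3 | (2S,5S)-2-(iodomethyl)-5-[(trimethylsilyl)ethynyl]oxolane | IC[C@@H]1CC[C@@H](C#C[Si](C)(C)C)O1
F3 | step 9 | methyl 4-[(2R,5S)-5-[(3E)-9-bromonon-3-en-1-yn-1-yl]oxolan-2-yl]butanoate | COC(=O)CCC[C@@H]1CC[C@@H](C#C/C=C/CCCCCBr)O1
F4 | step 9 | [(6E)-9-[(2S,5R)-5-(4-methoxy-4-oxobutyl)oxolan-2-yl]non-6-en-8-yn-1-yl]triphenylphosphonium bromide | [Br-].COC(=O)CCC[C@@H]1CC[C@@H](C#C/C=C/CCCCC[P+](c2ccccc2)(c2ccccc2)c2ccccc2)O1
F5 | step 9 | phosphorus ylide of F4, methyl 4-[(2R,5S)-5-[(3E)-9-(triphenyl-λ5-phosphanylidene)non-3-en-1-yn-1-yl]oxolan-2-yl]butanoate | COC(=O)CCC[C@@H]1CC[C@@H](C#C/C=C/CCCCC=P(c2ccccc2)(c2ccccc2)c2ccccc2)O1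
F6 | step 8 | (2E)-3-(tributylstannyl)prop-2-enal | CCCC[Sn](CCCC)(CCCC)/C=C/C=O
F7 | step 8 | tributyl[(1E,3Z,9E)-10-iododeca-1,3,9-trien-1-yl]stannane | I/C=C/CCCC/C=C\C=C\[Sn](CCCC)(CCCC)CCCC
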